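## Structural features

The target is a resveratrol trimer made of two 2-aryl-2,3-dihydrobenzofurans. Unit 1 (O1, C2, C3 fused to ring A) carries a 4-hydroxyphenyl group on C2, a hydroxyl on C4 and an (E)-4-hydroxystyryl group on C6. Its C3 is bonded to C6′ of ring B, the benzo ring of unit 2. Unit 2 (O1′, C2′, C3′) has the same substitution pattern and carries on C3′ the 3,5-dihydroxyphenyl ring C. The four stereocentres form two adjacent pairs, C2/C3 (R,R) and C2′/C3′ (S,S), both trans; ring B separates the pairs, so neither can steer the other. The fragile groups are the two O–C2 bonds, which are 4-oxybenzylic aryl ethers that ionise in acid and open through a quinone methide once the para phenol is free in base, the stilbene (acid and light), and seven oxidisable phenols. The real difficulty is the sp3–sp2 bond C3–C6′ between two crowded halves, with trans control at C3, together with absolute control of two ring pairs of opposite hand. The key step uses the fact that ring C is attached to C3′ through the carbon meta to both of its hydroxyls, the pattern of a folded 3,5,7-trioxo chain, so ring C can be grown by an aldol closure from an acyl group on C3′. Unit 2 can therefore be made as a 3-carboxylic acid, the mirror image of the acid that serves unit 1 as a radical precursor.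

## Logic of the disconnections

28 to 27: the seven O–CH3 bonds are cut. Methyl ethers are the only phenol masks that pass through the carbenoid, strong base, organolithium, palladium and nickel steps, so all late chemistry runs on a compound that cannot ionise or oxidise. The forward step must leave O1–C2, O1′–C2′ and the alkene in place, or let an opened ring close again trans.

27 to 24 and 26: the C3–C6′ bond is cut, the only bond between the halves. C3 becomes a radical released from a carboxylate and C6′ an aryl nucleophile from a bromide, which gives two fragments of similar size from one common intermediate. The forward step must deliver the aryl group trans to the C2 aryl group, and 24 must carry no aryl halide, which is why the styryl group is already present.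

26 to 25 to 18 to 17: the C6′–metal bonds go back to C6′–Br, and the two ring C methyl ethers are cut. Halogen–metal exchange must be faster than any deprotonation at C3′.

17 to 16 (key step): the ring C bond between the carbon attached to C3′ and one ortho carbon is cut, and the two hydroxyl-bearing carbons return to ketones. Six ring carbons reduce to an acyl group on C3′ plus a five-carbon diketone. The forward step must close through carbon, not oxygen, and must leave C2′, C3′ and O1′–C2′ intact.

16 to 12 and 13 (through 14 and 15): the bond between the carbonyl carbon on C3′ and the adjacent CH2 is cut. The chain comes from a bulk diketone. Acyl transfer must beat proton transfer from C3′–H, hence the activated acyl donor and low temperature.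

24 to 23 to 21 and 22: the acyl–O bond of the activating group and the C6–vinyl bond are cut. Forming the stilbene before fragment union removes the only aryl halide from the nickel step. The forward step must give the E alkene on a free acid.

12 to 10 (through 11) and 21 to 19 (through 20): no skeletal bond is cut; C3 is taken back to the cis configuration and the acid to its methyl ester. Base must equilibrate C3 without opening the ring.

10 and 19 to 9: the C2–C3 bond is cut in both. One achiral diazo ester gives both mirror-image series by a change of catalyst hand. The insertion must choose the benzylic CH2 over the neighbouring OCH3 and one enantiotopic hydrogen.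

9 to 8 to 7 to 6 to 4 and 5: the diazo group, the ester methyl, the nitrile nitrogen and the aryl-CH2–C bond are removed in turn. The homologation must stay basic, because the 4-methoxybenzyl ether does not tolerate acid.

4 to 2 and 3, and 2 to 1: the benzylic O–C bond and one O–CH3 bond are cut, leading to three purchasable compounds. Only one of the two equivalent methoxy groups may be removed.

## Other disconnections considered

Alternative 1: The cut goes through both ring oxygens. O1–C2 and O1′–C2′ of the fully methylated trimer A2 (seven methoxy groups, identical with 27) are opened to A1, in which rings A and B carry free phenols next to C3 and C3′ and C2 and C2′ are secondary 4-methoxybenzylic alcohols. In the forward sense CF3CO2H or BF3·OEt2 would ionise both alcohols and each cation would be taken by its neighbouring phenol, closing both rings in one flask.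
- In its favour: the carbinol configuration is lost in the cation, so only C3 and C3′ need to be set; closure trans to the C3 or C3′ aryl group is both the kinetic and the thermodynamic result; the acid-labile rings appear last.
- Against it here: A1 is twice a 1,1,2-triarylethane, and setting C3 and C3′ in opposite absolute sense is the problem the cut leaves open. Two phenols must stay free beside seven methyl ethers, and the cations form next to an electron-rich stilbene.
- Comparison: the trans control from C3 and C3′ is at least the equal of the radical capture in step 16, probably the better. Ring C would be bought whole, which is better step economy for that ring. The chosen plan is stronger in how absolute configuration is supplied (one diazo ester, two catalyst hands) and in setting every stereocentre on a small molecule.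

Alternative 2: The cut is C3′–C3a′ of the trans ester A4 (identical with 11), which goes back to the flavanone A3. In the forward sense PhI(OAc)2 and H2SO4 in trimethyl orthoformate would convert A3 through its enol ether into a C3 iodane; ring B then shifts to C3 as iodobenzene leaves, the six-membered ring contracts, and the old carbonyl carbon becomes the ester.
- In its favour: the trans ring is delivered directly, there is no diazo compound and no precious metal, and A3 is two or three steps from an acetophenone and 4-methoxybenzaldehyde.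
- Against it here: absolute configuration rests on A3. Flavanones with a 5-alkoxy group are hard to obtain in high enantiomeric purity and racemise through the open chalcone in acid, the medium of the contraction.
- Comparison: this is another way to the same ester, so everything from step 8 on, the key step included, would stay. It is better in step count to the ester and in safety on scale, and equal in control of relative configuration. The chosen plan is better in enantiocontrol and in giving both mirror-image series from one intermediate.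

Alternative 3: Ring B is divided into a four-carbon and a two-carbon piece. C3a′–C4′, C7′–C7a′ and C4′–C5′ of phenol A7 are cut, giving cyclobutenone A5 (unit 1 bonded through C3) and siloxyalkyne A6. In the forward sense, heating would open A5 to a vinylketene; [2+2] addition of A6, four-electron opening, six-electron closure and tautomerisation would give A7.
- In its favour: the C3–C6′ bond exists before ring B does, so no sp3–sp2 coupling and no diastereoselection at C3 during fragment union; the polarity of ketene and ynol ether fixes the regiochemistry; the two ring B oxygens are differentiated.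
- Against it here: A5 needs several steps from a unit 1 acid; the thermal step meets a benzylic ether and an acid-labile ring; A7 still lacks C2′ and its aryl group, so O1′–C2′ and C2′–C3′ must be built afterwards with no evident control of absolute configuration.
- Comparison: on the C3–C6′ bond this alternative is the better, since it removes the least certain step of the chosen route. On step economy and on control of the C2′/C3′ pair the chosen plan is better.

Key step: step 10

Assumption: one enantiomer of Rh2(PTTL)4, dirhodium tetrakis[N-phthaloyl-tert-leucinate], is taken to give the (2S,3R) cis ester 10 and the other its mirror image 19; the two catalysts are assigned to their steps by a test reaction.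

Remark: the target has seven phenols, so the fully methylated trimer 27 is a heptamethyl ether.

## Route

Step 1
Reactants: 1 4-bromo-2,6-dimethoxybenzaldehyde
Product: 2 4-bromo-2-hydroxy-6-methoxybenzaldehyde
Conditions: BCl3 (1.2 equiv), CH2Cl2, −78 → 0 °C; then H2O
Reagents that add atoms: none
Why: Chelation-directed ether cleavage: boron binds the aldehyde oxygen and one ortho methoxy oxygen in a six-membered chelate, so only that methyl group is lost as chloromethane and the second ether stays.

Step 2
Reactants: 2 4-bromo-2-hydroxy-6-methoxybenzaldehyde; 3 4-methoxybenzyl chloride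
Product: 4 4-bromo-2-methoxy-6-[(4-methoxyphenyl)methoxy]benzaldehyde
Conditions: K2CO3, NaI (cat.), DMF, 60 °C
Reagents that add atoms: none
Why: Williamson etherification of the phenoxide; the hydrogen-bonded hydroxyl needs warm DMF, and no other nucleophile is present.

Step 3
Reactants: 4 4-bromo-2-methoxy-6-[(4-methoxyphenyl)methoxy]benzaldehyde; 5 p-toluenesulfonylmethyl isocyanide (TosMIC)
Product: 6 2-{4-bromo-2-methoxy-6-[(4-methoxyphenyl)methoxy]phenyl}acetonitrile
Conditions: t-BuOK, DME, −40 °C; then MeOH, 65 °C
Reagents that add atoms: none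
Why: Van Leusen reductive cyanation: the TosMIC anion adds to the aldehyde, the oxazoline opens to an N-(1-tosylvinyl)formamide, and methanolysis with loss of sulfinate leaves the nitrile with one more carbon. The medium is basic throughout, which the acid-labile 4-methoxybenzyl ether needs.

Step 4
Reactants: 6 2-{4-bromo-2-methoxy-6-[(4-methoxyphenyl)methoxy]phenyl}acetonitrile
Product: 7 2-{4-bromo-2-methoxy-6-[(4-methoxyphenyl)methoxy]phenyl}acetic acid
Conditions: KOH, EtOH–H2O, 90 °C; then 1 M HCl, 0 °C
Reagents that add atoms: water, O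
Why: Base hydrolysis of the nitrile through the amide; aryl bromide and both ethers are inert to hydroxide.

Step 5
Reactants: 7 2-{4-bromo-2-methoxy-6-[(4-methoxyphenyl)methoxy]phenyl}acetic acid
Product: 8 methyl 2-{4-bromo-2-methoxy-6-[(4-methoxyphenyl)methoxy]phenyl}acetate
Conditions: MeI, K2CO3, DMF, 25 °C
Reagents that add atoms: iodomethane, CI
Why: SN2 alkylation of the carboxylate; it avoids the acid of a Fischer esterification.

Step 6
Reactants: 8 methyl 2-{4-bromo-2-methoxy-6-[(4-methoxyphenyl)methoxy]phenyl}acetate
Product: 9 methyl 2-diazo-2-{4-bromo-2-methoxy-6-[(4-methoxyphenyl)methoxy]phenyl}acetate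
Conditions: 4-acetamidobenzenesulfonyl azide, DBU, MeCN, 0 → 25 °C
Reagents that add atoms: 4-acetamidobenzenesulfonyl azide, CC(=O)Nc1ccc(cc1)S(=O)(=O)N=[N+]=[N-]
Why: Regitz diazo transfer: the arylacetate enolate attacks the terminal nitrogen of the sulfonyl azide and the triazene collapses to the aryldiazoacetate and the sulfonamide.

Step 7
Reactants: 9 methyl 2-diazo-2-{4-bromo-2-methoxy-6-[(4-methoxyphenyl)methoxy]phenyl}acetate
Product: 10 methyl (2S,3R)-6-bromo-4-methoxy-2-(4-methoxyphenyl)-2,3-dihydro-1-benzofuran-3-carboxylate (cis)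
Conditions: Rh2(PTTL)4 (1 mol %, the enantiomer that gives the 2S,3R ester), toluene, −60 °C
Reagents that add atoms: none
Why: Intramolecular C–H insertion of a donor/acceptor rhodium carbenoid into the OCH2Ar group five atoms away; that C–H is activated by oxygen and by the 4-methoxyphenyl ring and should far outrun the primary C–H of the flanking OCH3. The concerted insertion should close the ring cis, and the chiral carboxylate ligands choose the enantiotopic hydrogen and so set C2 as S; C3 is corrected in step 8.

Step 8
Reactants: 10 methyl (2S,3R)-6-bromo-4-methoxy-2-(4-methoxyphenyl)-2,3-dihydro-1-benzofuran-3-carboxylate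
Product: 12 (2S,3S)-6-bromo-4-methoxy-2-(4-methoxyphenyl)-2,3-dihydro-1-benzofuran-3-carboxylic acid, via trans methyl ester 11 (not isolated)
Conditions: NaOMe, MeOH, 25 °C; then aq. NaOH, 50 °C; then 1 M HCl, 0 °C
Reagents that add atoms: water, O
Why: Methoxide equilibrates C3 through the ester enolate to the more stable trans ester 11, while C2, which has no acidic hydrogen, keeps its configuration; hydroxide then saponifies. Expulsion of O1 from the enolate would be the reverse of a 5-endo-trig closure and is not expected at this temperature.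

Step 9
Reactants: 12 (2S,3S)-6-bromo-4-methoxy-2-(4-methoxyphenyl)-2,3-dihydro-1-benzofuran-3-carboxylic acid; 13 pentane-2,4-dione
Product: 16 1-[(2S,3S)-6-bromo-4-methoxy-2-(4-methoxyphenyl)-2,3-dihydro-1-benzofuran-3-yl]hexane-1,3,5-trione, via acyl imidazole 14 (not isolated), via diketone dianion 15 (not isolated)
Conditions: 12, 1,1′-carbonyldiimidazole, THF, 25 °C; separately 13 (3 equiv), LDA (6 equiv), THF, −78 → 0 °C; mix at −78 → −40 °C; then 1 M HCl, 0 °C
Reagents that add atoms: 1,1′-carbonyldiimidazole, O=C(n1ccnc1)n1ccnc1 (imidazolyl group of 14 only); lithium diisopropylamide, CC(C)N([Li])C(C)C (lithium of 15 only)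
Why: Claisen-type C-acylation: the terminal carbanion of dianion 15 attacks acyl imidazole 14, which is electrophilic enough to react at −78 °C, where proton transfer from C3′–H is slow. Excess 15 is used because 16 is deprotonated as it forms; C3′ may enolise on the way but returns trans, and C2′ is untouched.

Step 10
Reactants: 16 1-[(2S,3S)-6-bromo-4-methoxy-2-(4-methoxyphenyl)-2,3-dihydro-1-benzofuran-3-yl]hexane-1,3,5-trione
Product: 17 5-[(2S,3S)-6-bromo-4-methoxy-2-(4-methoxyphenyl)-2,3-dihydro-1-benzofuran-3-yl]benzene-1,3-diol
Conditions: KOH (4 equiv), MeOH, 25 → 45 °C, argon; then 1 M HCl, 0 °C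
Reagents that add atoms: none
Why: Hydroxide holds 16 as the enolate of one 1,3-dicarbonyl unit; a small equilibrium share of the isomeric C5=C6 enolate lets the terminal methyl carbon add to the C1 ketone next to C3′, and the aldol then loses water and enolises twice to the aromatic ring, which makes the sequence irreversible. The closest known reaction type is the base-mediated aldol cyclisation of 1-substituted hexane-1,3,5-triones to 5-substituted resorcinols, the laboratory form of the polyketide fold. Ring C closes in the 6-(enolendo)-exo-trig mode, with the enolate C5=C6 inside the new ring and the C1 carbonyl oxygen outside it. No stereocentre is made: C2′ has no acidic hydrogen, and C3′, should it enolise at all, returns to the more stable trans arrangement. Three selectivities are needed. Closure through carbon must beat closure through oxygen to the 4-pyranone; that cyclodehydration is an acid-side pathway and is shut off in base. The aldol must beat retro-Claisen cleavage of the chain, which mild temperature and a modest excess of base hold back. The O1′–C2′ bond must survive: the C1 carbonyl is tied up in the chain enolate, so C3′–H is hardly acidic, expulsion of O1′ would be the reverse of a 5-endo-trig closure, and the methyl ether on the 2-aryl ring blocks the quinone-methide opening that a free para-phenoxide would allow.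

Step 11
Reactants: 17 5-[(2S,3S)-6-bromo-4-methoxy-2-(4-methoxyphenyl)-2,3-dihydro-1-benzofuran-3-yl]benzene-1,3-diol
Product: 18 (2S,3S)-6-bromo-3-(3,5-dimethoxyphenyl)-4-methoxy-2-(4-methoxyphenyl)-2,3-dihydro-1-benzofuran
Conditions: MeI, K2CO3, acetone, 56 °C
Reagents that add atoms: iodomethane, CI
Why: Williamson methylation of both phenoxides; the ethers are needed because free phenols would quench the aryllithium of step 16.

Step 12
Reactants: 9 methyl 2-diazo-2-{4-bromo-2-methoxy-6-[(4-methoxyphenyl)methoxy]phenyl}acetate
Product: 19 methyl (2R,3S)-6-bromo-4-methoxy-2-(4-methoxyphenyl)-2,3-dihydro-1-benzofuran-3-carboxylate (cis)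
Conditions: Rh2(PTTL)4 (1 mol %, the enantiomer that gives the 2R,3S ester), toluene, −60 °C
Reagents that add atoms: none
Why: The same carbenoid C–H insertion as step 7 with the mirror-image catalyst, which should select the other enantiotopic hydrogen and set C2 as R.

Step 13
Reactants: 19 methyl (2R,3S)-6-bromo-4-methoxy-2-(4-methoxyphenyl)-2,3-dihydro-1-benzofuran-3-carboxylate
Product: 21 (2R,3R)-6-bromo-4-methoxy-2-(4-methoxyphenyl)-2,3-dihydro-1-benzofuran-3-carboxylic acid, via ent-trans methyl ester 20 (not isolated)
Conditions: NaOMe, MeOH, 25 °C; then aq. NaOH, 50 °C; then 1 M HCl, 0 °C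
Reagents that add atoms: water, O
Why: Enolate equilibration to the trans ester and saponification as in step 8; a single diastereomer is convenient although C3 becomes planar in step 16.

Step 14
Reactants: 21 (2R,3R)-6-bromo-4-methoxy-2-(4-methoxyphenyl)-2,3-dihydro-1-benzofuran-3-carboxylic acid; 22 4-methoxystyrene
Product: 23 (2R,3R)-4-methoxy-2-(4-methoxyphenyl)-6-[(E)-2-(4-methoxyphenyl)ethenyl]-2,3-dihydro-1-benzofuran-3-carboxylic acid
Conditions: Pd(OAc)2 (5 mol %), P(o-tol)3 (10 mol %), Et3N (3 equiv), DMF, 100 °C; then 1 M HCl
Reagents that add atoms: none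
Why: Heck reaction: oxidative addition of zerovalent palladium to C6–Br, syn insertion of the styrene at its unsubstituted carbon and syn β-hydride elimination give the E-stilbene. The acid travels as its triethylammonium salt.

Step 15
Reactants: 23 (2R,3R)-4-methoxy-2-(4-methoxyphenyl)-6-[(E)-2-(4-methoxyphenyl)ethenyl]-2,3-dihydro-1-benzofuran-3-carboxylic acid
Product: 24 4,5,6,7-tetrachloro-1,3-dioxoisoindolin-2-yl (2R,3R)-4-methoxy-2-(4-methoxyphenyl)-6-[(E)-2-(4-methoxyphenyl)ethenyl]-2,3-dihydro-1-benzofuran-3-carboxylate
Conditions: N-hydroxytetrachlorophthalimide, N,N′-diisopropylcarbodiimide, DMAP (cat.), CH2Cl2, 25 °C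
Reagents that add atoms: N-hydroxytetrachlorophthalimide, ON1C(=O)c2c(C1=O)c(Cl)c(Cl)c(Cl)c2Cl
Why: Carbodiimide esterification gives the redox-active ester, whose N–O bond accepts an electron in step 16.

Step 16
Reactants: 18 (2S,3S)-6-bromo-3-(3,5-dimethoxyphenyl)-4-methoxy-2-(4-methoxyphenyl)-2,3-dihydro-1-benzofuran; 24 the redox-active ester of step 15
Product: 27 (2R,3R)-3-[(2S,3S)-3-(3,5-dimethoxyphenyl)-4-methoxy-2-(4-methoxyphenyl)-2,3-dihydro-1-benzofuran-6-yl]-4-methoxy-2-(4-methoxyphenyl)-6-[(E)-2-(4-methoxyphenyl)ethenyl]-2,3-dihydro-1-benzofuran (heptamethyl ether), via aryllithium 25 (not isolated), via arylzinc chloride 26 (not isolated)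
Conditions: 18 (2 equiv), n-BuLi, THF, −78 °C; ZnCl2, −78 → 25 °C; then 24, NiCl2·glyme (20 mol %), 4,4′-di-tert-butyl-2,2′-bipyridine (40 mol %), THF–DMF, 25 °C
Reagents that add atoms: n-butyllithium, [Li]CCCC (lithium of 25 only); zinc chloride, Cl[Zn]Cl (zinc and chlorine of 26 only)
Why: Nickel-catalysed decarboxylative arylation, a Negishi-type coupling of a redox-active ester: electron transfer from an arylnickel species fragments 24 to carbon dioxide, the phthalimide anion and the C3 benzylic radical, which nickel captures and couples with the aryl group of 26 by reductive elimination. C3 is set by the substrate: the aryl group should arrive on the face of the planar radical away from the C2 aryl group, giving the trans (2R,3R) ring. The ring O1–C2 bond lies near the nodal plane of the radical, so β-scission is not expected, and 24 has no aryl halide to compete for nickel.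

Step 17
Reactants: 27 the heptamethyl ether of step 16
Product: 28 5-[(2S,3S)-4-hydroxy-6-{(2R,3R)-4-hydroxy-2-(4-hydroxyphenyl)-6-[(E)-2-(4-hydroxyphenyl)ethenyl]-2,3-dihydro-1-benzofuran-3-yl}-2-(4-hydroxyphenyl)-2,3-dihydro-1-benzofuran-3-yl]benzene-1,3-diol (CNP0248228.3)
Conditions: BBr3 (20 equiv), CH2Cl2, −78 → 0 °C; then MeOH, aq. NaHCO3; argon, dark
Reagents that add atoms: none
Why: Lewis acid–base complexation of each aryl methyl ether followed by SN2 attack of bromide on the methyl carbon should free the seven phenols. If O1–C2 or O1′–C2′ ionises on the way, the benzylic cation has no partner but its own ortho oxygen and should close again trans under control of the untouched C3 or C3′; a cold quench keeps hydrogen bromide off the alkene.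

## Compound list

1 | 4-bromo-2,6-dimethoxybenzaldehyde | COc1cc(Br)cc(OC)c1C=O | starting material
2 | 4-bromo-2-hydroxy-6-methoxybenzaldehyde | COc1cc(Br)cc(O)c1C=O | intermediate
3 | 4-methoxybenzyl chloride | COc1ccc(CCl)cc1 | starting material
4 | 4-bromo-2-methoxy-6-[(4-methoxyphenyl)methoxy]benzaldehyde | COc1ccc(COc2cc(Br)cc(OC)c2C=O)cc1 | intermediate
5 | p-toluenesulfonylmethyl isocyanide (TosMIC) | Cc1ccc(cc1)S(=O)(=O)C[N+]#[C-] | starting material
6 | 2-{4-bromo-2-methoxy-6-[(4-methoxyphenyl)methoxy]phenyl}acetonitrile | COc1ccc(COc2cc(Br)cc(OC)c2CC#N)cc1 | intermediate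
7 | 2-{4-bromo-2-methoxy-6-[(4-methoxyphenyl)methoxy]phenyl}acetic acid | COc1ccc(COc2cc(Br)cc(OC)c2CC(=O)O)cc1 | intermediate
8 | methyl 2-{4-bromo-2-methoxy-6-[(4-methoxyphenyl)methoxy]phenyl}acetate | COc1ccc(COc2cc(Br)cc(OC)c2CC(=O)OC)cc1 | intermediate
9 | methyl 2-diazo-2-{4-bromo-2-methoxy-6-[(4-methoxyphenyl)methoxy]phenyl}acetate | COc1ccc(COc2cc(Br)cc(OC)c2C(=[N+]=[N-])C(=O)OC)cc1 | intermediate
10 | methyl (2S,3R)-6-bromo-4-methoxy-2-(4-methoxyphenyl)-2,3-dihydro-1-benzofuran-3-carboxylate (cis) | Brc1cc(OC)c2c(c1)O[C@H](c1ccc(OC)cc1)[C@@H]2C(=O)OC | intermediate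
11 | methyl (2S,3S)-6-bromo-4-methoxy-2-(4-methoxyphenyl)-2,3-dihydro-1-benzofuran-3-carboxylate (trans) | Brc1cc(OC)c2c(c1)O[C@H](c1ccc(OC)cc1)[C@H]2C(=O)OC | intermediate (not isolated)
12 | (2S,3S)-6-bromo-4-methoxy-2-(4-methoxyphenyl)-2,3-dihydro-1-benzofuran-3-carboxylic acid | Brc1cc(OC)c2c(c1)O[C@H](c1ccc(OC)cc1)[C@H]2C(=O)O | intermediate
13 | pentane-2,4-dione | CC(=O)CC(C)=O | starting material
14 | [(2S,3S)-6-bromo-4-methoxy-2-(4-methoxyphenyl)-2,3-dihydro-1-benzofuran-3-yl](1H-imidazol-1-yl)methanone | Brc1cc(OC)c2c(c1)O[C@H](c1ccc(OC)cc1)[C@H]2C(=O)n1ccnc1 | intermediate (not isolated)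
15 | dilithium dienolate (1,3-dianion) of pentane-2,4-dione | [Li+].[Li+].C=C([O-])C=C(C)[O-] | intermediate (not isolated)
16 | 1-[(2S,3S)-6-bromo-4-methoxy-2-(4-methoxyphenyl)-2,3-dihydro-1-benzofuran-3-yl]hexane-1,3,5-trione | Brc1cc(OC)c2c(c1)O[C@H](c1ccc(OC)cc1)[C@H]2C(=O)CC(=O)CC(C)=O | intermediate
17 | 5-[(2S,3S)-6-bromo-4-methoxy-2-(4-methoxyphenyl)-2,3-dihydro-1-benzofuran-3-yl]benzene-1,3-diol | Brc1cc(OC)c2c(c1)O[C@H](c1ccc(OC)cc1)[C@H]2c1cc(O)cc(O)c1 | intermediate
18 | (2S,3S)-6-bromo-3-(3,5-dimethoxyphenyl)-4-methoxy-2-(4-methoxyphenyl)-2,3-dihydro-1-benzofuran | Brc1cc(OC)c2c(c1)O[C@H](c1ccc(OC)cc1)[C@H]2c1cc(OC)cc(OC)c1 | intermediate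
19 | methyl (2R,3S)-6-bromo-4-methoxy-2-(4-methoxyphenyl)-2,3-dihydro-1-benzofuran-3-carboxylate (cis) | Brc1cc(OC)c2c(c1)O[C@@H](c1ccc(OC)cc1)[C@H]2C(=O)OC | intermediate
20 | methyl (2R,3R)-6-bromo-4-methoxy-2-(4-methoxyphenyl)-2,3-dihydro-1-benzofuran-3-carboxylate (trans) | Brc1cc(OC)c2c(c1)O[C@@H](c1ccc(OC)cc1)[C@@H]2C(=O)OC | intermediate (not isolated)
21 | (2R,3R)-6-bromo-4-methoxy-2-(4-methoxyphenyl)-2,3-dihydro-1-benzofuran-3-carboxylic acid | Brc1cc(OC)c2c(c1)O[C@@H](c1ccc(OC)cc1)[C@@H]2C(=O)O | intermediate
22 | 4-methoxystyrene | C=Cc1ccc(OC)cc1 | starting material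
23 | (2R,3R)-4-methoxy-2-(4-methoxyphenyl)-6-[(E)-2-(4-methoxyphenyl)ethenyl]-2,3-dihydro-1-benzofuran-3-carboxylic acid | COc1ccc(/C=C/c2cc(OC)c3c(c2)O[C@@H](c2ccc(OC)cc2)[C@@H]3C(=O)O)cc1 | intermediate
24 | 4,5,6,7-tetrachloro-1,3-dioxoisoindolin-2-yl ester of 23 | COc1ccc(/C=C/c2cc(OC)c3c(c2)O[C@@H](c2ccc(OC)cc2)[C@@H]3C(=O)ON2C(=O)c3c(Cl)c(Cl)c(Cl)c(Cl)c3C2=O)cc1 | intermediate
25 | [(2S,3S)-3-(3,5-dimethoxyphenyl)-4-methoxy-2-(4-methoxyphenyl)-2,3-dihydro-1-benzofuran-6-yl]lithium | [Li]c1cc(OC)c2c(c1)O[C@H](c1ccc(OC)cc1)[C@H]2c1cc(OC)cc(OC)c1 | intermediate (not isolated)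
26 | [(2S,3S)-3-(3,5-dimethoxyphenyl)-4-methoxy-2-(4-methoxyphenyl)-2,3-dihydro-1-benzofuran-6-yl]zinc chloride | Cl[Zn]c1cc(OC)c2c(c1)O[C@H](c1ccc(OC)cc1)[C@H]2c1cc(OC)cc(OC)c1 | intermediate (not isolated)
27 | (2R,3R,2′S,3′S) heptamethyl ether of the target | COc1ccc(/C=C/c2cc(OC)c3c(c2)O[C@@H](c2ccc(OC)cc2)[C@@H]3c2cc(OC)c3c(c2)O[C@H](c2ccc(OC)cc2)[C@H]3c2cc(OC)cc(OC)c2)cc1 | intermediate
28 | CNP0248228.3 | Oc1ccc(/C=C/c2cc(O)c3c(c2)O[C@@H](c2ccc(O)cc2)[C@@H]3c2cc(O)c3c(c2)O[C@H](c2ccc(O)cc2)[C@H]3c2cc(O)cc(O)c2)cc1 | target

## Step count and least certain steps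

Total: 17 steps. Longest linear sequence: 13 steps (1 to 11, 16, 17); steps 12 to 15 form the second branch from 9.

Step 10 (key step). The aldol addition may be slow at the α-branched, crowded C1 ketone. That leaves time for retro-Claisen cleavage of the chain by hydroxide or methoxide and for closure through oxygen during the acidic work-up. Fallback, from 12 back to 18: ring C is brought in whole. Acid 12 is converted with N-hydroxytetrachlorophthalimide and the carbodiimide into its redox-active ester F1. F1 is arylated with (3,5-dimethoxyphenyl)zinc chloride F2 (from 1-bromo-3,5-dimethoxybenzene by bromine–lithium exchange and ZnCl2), with Fe(acac)3 and 1,2-bis(diphenylphosphino)benzene as catalyst, because iron should leave the aryl bromide alone. Delivery anti to the C2′ aryl group should give 18 directly.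

Steps 7 and 12. Facial selection by the catalyst may be poor with a carbenoid flanked by two ortho substituents, and insertion into the methoxy C–H or carbene dimerisation may compete. Fallback, from 9 back to 12 and 21: Rh2(OAc)4 closes the ring without asymmetric induction to the racemic cis ester F3. The procedure of step 8 gives the racemic trans acid F4, and preparative chromatography on a chiral stationary phase separates it into 12 and 21. Both are needed, so neither half is discarded.

Step 9. Proton transfer from C3′–H of 14 to the strongly basic dianion may outrun acyl transfer, which would return the acid after work-up. Fallback, from 12 back to 16: a base-free acylation. Acid 12 is converted with 1-chloro-N,N,2-trimethylprop-1-en-1-amine under neutral conditions into the acid chloride F5. F5 is combined in CH2Cl2 at −78 → 20 °C with 2,4-bis(trimethylsilyloxy)penta-1,3-diene F6 (from 13 by two silylations). The terminal carbon of the masked dianion is acylated, and aqueous work-up should release 16.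

Step 16. Capture of the C3 radical by nickel may be slow, because C3 lies between the C2 aryl group and the C4 methoxy group; radical dimerisation or reduction would follow. The trans preference may also be incomplete, and 26 may be lost by protonation. Fallback, from 25 and 4 back to 27: the C3–C6′ bond is made first by carbonyl addition and the ring is closed afterwards.
- Aryllithium 25 adds to aldehyde 4 to give the diaryl carbinol F7, and MnO2 oxidises it to the diaryl ketone F8.
- Hydrazine under forcing conditions (n-butanol, 120 °C) gives the hydrazone F9, and MnO2 oxidises it to the diaryldiazomethane F10, which is not isolated.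
- Rh2(PTAD)4, in the hand that sets C3 as R, should insert the carbene into the OCH2Ar group to give the cis ring F11.
- CF3CO2H in CH2Cl2 at 0 °C ionises O1–C2 reversibly and should settle the ring trans as the bromide F12, with C3 unchanged.
- The Heck reaction of F12 with 22 under the conditions of step 14 gives 27.

Step 17. Seven ether cleavages need excess BBr3 and time. During that time hydrogen bromide may add to the stilbene, benzylic cations may attack the alkene, and an ionised ring may fail to close again. Fallback, from 21 and 26 back to 28: the stilbene is made after the ether cleavage.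
- Acid 21 is converted into its redox-active ester F13, and F13 is coupled with 26 under Fe(acac)3 and 1,2-bis(diphenylphosphino)benzene to the bromide F12.
- BBr3 should convert F12 into the hexaphenol bromide F14.
- The Heck reaction of F14 with 4-acetoxystyrene gives the monoacetate F15, and K2CO3 in methanol removes the acetyl group to give 28.

## Further compounds

F1 | step 10 | 4,5,6,7-tetrachloro-1,3-dioxoisoindolin-2-yl (2S,3S)-6-bromo-4-methoxy-2-(4-methoxyphenyl)-2,3-dihydro-1-benzofuran-3-carboxylate | Brc1cc(OC)c2c(c1)O[C@H](c1ccc(OC)cc1)[C@H]2C(=O)ON1C(=O)c2c(Cl)c(Cl)c(Cl)c(Cl)c2C1=O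
F2 | step 10 | (3,5-dimethoxyphenyl)zinc chloride | COc1cc(OC)cc([Zn]Cl)c1
F3 | step 7 | racemic methyl cis-6-bromo-4-methoxy-2-(4-methoxyphenyl)-2,3-dihydro-1-benzofuran-3-carboxylate (one enantiomer drawn) | Brc1cc(OC)c2c(c1)O[C@H](c1ccc(OC)cc1)[C@@H]2C(=O)OC
F4 | step 7 | racemic trans-6-bromo-4-methoxy-2-(4-methoxyphenyl)-2,3-dihydro-1-benzofuran-3-carboxylic acid (one enantiomer drawn) | Brc1cc(OC)c2c(c1)O[C@H](c1ccc(OC)cc1)[C@H]2C(=O)O
F5 | step 9 | (2S,3S)-6-bromo-4-methoxy-2-(4-methoxyphenyl)-2,3-dihydro-1-benzofuran-3-carbonyl chloride | Brc1cc(OC)c2c(c1)O[C@H](c1ccc(OC)cc1)[C@H]2C(Cl)=O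
F6 | step 9 | 2,4-bis(trimethylsilyloxy)penta-1,3-diene | C=C(O[Si](C)(C)C)C=C(C)O[Si](C)(C)C
F7 | step 16 | {4-bromo-2-methoxy-6-[(4-methoxyphenyl)methoxy]phenyl}[(2S,3S)-3-(3,5-dimethoxyphenyl)-4-methoxy-2-(4-methoxyphenyl)-2,3-dihydro-1-benzofuran-6-yl]methanol (either carbinol configuration) | COc1ccc(COc2cc(Br)cc(OC)c2C(O)c2cc(OC)c3c(c2)O[C@H](c2ccc(OC)cc2)[C@H]3c2cc(OC)cc(OC)c2)cc1
F8 | step 16 | the corresponding diaryl ketone | COc1ccc(COc2cc(Br)cc(OC)c2C(=O)c2cc(OC)c3c(c2)O[C@H](c2ccc(OC)cc2)[C@H]3c2cc(OC)cc(OC)c2)cc1
F9 | step 16 | hydrazone of the diaryl ketone | COc1ccc(COc2cc(Br)cc(OC)c2C(=NN)c2cc(OC)c3c(c2)O[C@H](c2ccc(OC)cc2)[C@H]3c2cc(OC)cc(OC)c2)cc1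
F10 | step 16 | the corresponding diaryldiazomethane | COc1ccc(COc2cc(Br)cc(OC)c2C(=[N+]=[N-])c2cc(OC)c3c(c2)O[C@H](c2ccc(OC)cc2)[C@H]3c2cc(OC)cc(OC)c2)cc1
F11 | step 16 | (2S,3R)-6-bromo-3-[(2S,3S)-3-(3,5-dimethoxyphenyl)-4-methoxy-2-(4-methoxyphenyl)-2,3-dihydro-1-benzofuran-6-yl]-4-methoxy-2-(4-methoxyphenyl)-2,3-dihydro-1-benzofuran (cis) | Brc1cc(OC)c2c(c1)O[C@H](c1ccc(OC)cc1)[C@@H]2c1cc(OC)c2c(c1)O[C@H](c1ccc(OC)cc1)[C@H]2c1cc(OC)cc(OC)c1
F12 | step 16 | (2R,3R)-6-bromo-3-[(2S,3S)-3-(3,5-dimethoxyphenyl)-4-methoxy-2-(4-methoxyphenyl)-2,3-dihydro-1-benzofuran-6-yl]-4-methoxy-2-(4-methoxyphenyl)-2,3-dihydro-1-benzofuran (trans) | Brc1cc(OC)c2c(c1)O[C@@H](c1ccc(OC)cc1)[C@@H]2c1cc(OC)c2c(c1)O[C@H](c1ccc(OC)cc1)[C@H]2c1cc(OC)cc(OC)c1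
F13 | step 17 | 4,5,6,7-tetrachloro-1,3-dioxoisoindolin-2-yl (2R,3R)-6-bromo-4-methoxy-2-(4-methoxyphenyl)-2,3-dihydro-1-benzofuran-3-carboxylate | Brc1cc(OC)c2c(c1)O[C@@H](c1ccc(OC)cc1)[C@@H]2C(=O)ON1C(=O)c2c(Cl)c(Cl)c(Cl)c(Cl)c2C1=O
F14 | step 17 | 5-[(2S,3S)-6-{(2R,3R)-6-bromo-4-hydroxy-2-(4-hydroxyphenyl)-2,3-dihydro-1-benzofuran-3-yl}-4-hydroxy-2-(4-hydroxyphenyl)-2,3-dihydro-1-benzofuran-3-yl]benzene-1,3-diol | Brc1cc(O)c2c(c1)O[C@@H](c1ccc(O)cc1)[C@@H]2c1cc(O)c2c(c1)O[C@H](c1ccc(O)cc1)[C@H]2c1cc(O)cc(O)c1
F15 | step 17 | acetate of 28 at the stilbene 4-hydroxyl | CC(=O)Oc1ccc(/C=C/c2cc(O)c3c(c2)O[C@@H](c2ccc(O)cc2)[C@@H]3c2cc(O)c3c(c2)O[C@H](c2ccc(O)cc2)[C@H]3c2cc(O)cc(O)c2)cc1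
A1 | alternative 1 | open-chain form of A2 with O1–C2 and O1′–C2′ opened: free phenols on rings A and B, CH(OH)(4-methoxyphenyl) groups at C2 and C2′ (either carbinol configuration), C3 and C3′ as in 27 | COc1ccc(/C=C/c2cc(OC)c(c(O)c2)[C@H](C(O)c2ccc(OC)cc2)c2cc(OC)c(c(O)c2)[C@@H](C(O)c2ccc(OC)cc2)c2cc(OC)cc(OC)c2)cc1
A2 | alternative 1 | (2R,3R,2′S,3′S) heptamethyl ether of the target (identical with 27) | COc1ccc(/C=C/c2cc(OC)c3c(c2)O[C@@H](c2ccc(OC)cc2)[C@@H]3c2cc(OC)c3c(c2)O[C@H](c2ccc(OC)cc2)[C@H]3c2cc(OC)cc(OC)c2)cc1
A3 | alternative 2 | (2S)-7-bromo-5-methoxy-2-(4-methoxyphenyl)-2,3-dihydro-4H-chromen-4-one | COc1ccc(cc1)[C@@H]1CC(=O)c2c(OC)cc(Br)cc2O1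
A4 | alternative 2 | methyl (2S,3S)-6-bromo-4-methoxy-2-(4-methoxyphenyl)-2,3-dihydro-1-benzofuran-3-carboxylate (identical with 11) | Brc1cc(OC)c2c(c1)O[C@H](c1ccc(OC)cc1)[C@H]2C(=O)OC
A5 | alternative 3 | 3-[(2R,3R)-6-bromo-4-methoxy-2-(4-methoxyphenyl)-2,3-dihydro-1-benzofuran-3-yl]cyclobut-2-en-1-one | Brc1cc(OC)c2c(c1)O[C@@H](c1ccc(OC)cc1)[C@@H]2C1=CC(=O)C1
A6 | alternative 3 | {[3-(3,5-dimethoxyphenyl)-3-methoxyprop-1-yn-1-yl]oxy}tri(propan-2-yl)silane (either configuration) | COC(C#CO[Si](C(C)C)(C(C)C)C(C)C)c1cc(OC)cc(OC)c1
A7 | alternative 3 | 5-[(2R,3R)-6-bromo-4-methoxy-2-(4-methoxyphenyl)-2,3-dihydro-1-benzofuran-3-yl]-2-[(3,5-dimethoxyphenyl)(methoxy)methyl]-3-{[tri(propan-2-yl)silyl]oxy}phenol (either configuration at the ether carbon) | Brc1cc(OC)c2c(c1)O[C@@H](c1ccc(OC)cc1)[C@@H]2c1cc(O)c(C(OC)c2cc(OC)cc(OC)c2)c(O[Si](C(C)C)(C(C)C)C(C)C)c1
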